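**Assumption:** 5-bromo-2-hydroxy-4-methoxybenzaldehyde and 7-hydroxy-2-oxo-2H-chromene-8-carbaldehyde are taken as catalogue compounds. The absolute sense of the Diels–Alder step is assigned from the accepted model for this catalyst class, not from a precedent on this diene.

## Retrosynthetic overview

1. Last C–C bond: the (E)-CH=CH link between the quaternary ring carbon and coumarin C8 is cut into two aldehydes. The 8-formylcoumarin carbon is used with reversed polarity (tosylhydrazone → diazo → phosphite ylide), so two carbonyl carbons are joined directly and the E geometry is set in the same step.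
2. The cyclohexene carbaldehyde comes from a catalytic enantioselective endo Diels–Alder reaction of a 6-(3-methylbutadienyl)coumarin with methacrolein. This step forms the carbocycle and both stereocentres.
3. The diene comes from 6-bromo-7-methoxycoumarin by Heck coupling with 2-methylbut-3-en-2-ol and dehydration. The bromocoumarin comes from a bromosalicylaldehyde by Wittig olefination and lactonisation.
4. Ring order: lactone ring of the 6-substituted coumarin (step 1), then the cyclohexene (step 4). The 8-substituted coumarin is bought with both rings in place and only O-methylated.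

## Route

**Step 1**
Reactants: 1 5-bromo-2-hydroxy-4-methoxybenzaldehyde; 2 ethyl 2-(triphenyl-λ5-phosphanylidene)acetate
Product: 4 6-bromo-7-methoxy-2H-chromen-2-one, via cinnamate ester 3 (not isolated)
Conditions: PhNEt2, reflux (215 °C), 5 h
Reagents that add atoms: none
Why: Wittig olefination with a stabilised ylide followed by thermal E/Z isomerisation and lactonisation is the classical one-pot coumarin synthesis from a salicylaldehyde; no stereocentre is formed.

**Step 2**
Reactants: 4 6-bromo-7-methoxy-2H-chromen-2-one; 5 2-methylbut-3-en-2-ol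
Product: 6 6-[(E)-3-hydroxy-3-methylbut-1-en-1-yl]-7-methoxy-2H-chromen-2-one
Conditions: Pd(OAc)2 (5 mol%), P(2-MeC6H4)3 (10 mol%), Et3N, DMF, 100 °C
Reagents that add atoms: none
Why: Mizoroki–Heck reaction in which the aryl–palladium species adds to the terminal alkene carbon and β-hydride elimination can only occur towards the arene side because the carbinol carbon has no hydrogen, so the E-styrenyl tertiary alcohol forms and the unreactive coumarin C3=C4 bond is left alone.

**Step 3**
Reactants: 6 6-[(E)-3-hydroxy-3-methylbut-1-en-1-yl]-7-methoxy-2H-chromen-2-one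
Product: 8 7-methoxy-6-[(E)-3-methylbuta-1,3-dien-1-yl]-2H-chromen-2-one, via tertiary mesylate 7 (not isolated)
Conditions: MsCl, Et3N (excess), CH2Cl2, 0 °C to rt; product kept cold with a trace of BHT and used at once
Reagents that add atoms: none
Why: Sulfene mesylation of the tertiary allylic alcohol followed by amine-promoted E1/E2 elimination towards a methyl group (the only β-hydrogens available) gives the conjugated E-diene under non-acidic conditions that spare the electron-rich diene.

**Step 4**
Reactants: 8 7-methoxy-6-[(E)-3-methylbuta-1,3-dien-1-yl]-2H-chromen-2-one; 9 2-methylprop-2-enal (methacrolein)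
Product: 10 (1S,2S)-2-(7-methoxy-2-oxo-2H-chromen-6-yl)-1,4-dimethylcyclohex-3-ene-1-carbaldehyde
Conditions: (S)-3,3-diphenyl-1-(2-methylphenyl)tetrahydro-1H,3H-pyrrolo[1,2-c][1,3,2]oxazaborole (20 mol%), HN(SO2CF3)2 (16 mol%), CH2Cl2, −78 °C to −40 °C
Reagents that add atoms: none
Why: Enantioselective Diels–Alder reaction under cationic oxazaborolidine Lewis acid catalysis, in which the 1-aryl-3-methyldiene adds to boron-bound s-trans methacrolein with ortho/para regiochemistry and formyl-endo orientation (CHO cis to the aryl group, methyl trans), while the catalyst phenyl group blocks one enal face so that the diene attacks the Re face of the α-carbon and the (1S,2S) adduct carries both stereocentres of the target.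

**Step 5**
Reactants: 11 7-hydroxy-2-oxo-2H-chromene-8-carbaldehyde
Product: 12 7-methoxy-2-oxo-2H-chromene-8-carbaldehyde
Conditions: K2CO3, acetone, reflux
Reagents that add atoms: methyl iodide (CI)
Why: Williamson O-methylation of the phenol (SN2) with a base mild enough to leave the lactone and the non-enolisable aldehyde intact.

**Step 6**
Reactants: 12 7-methoxy-2-oxo-2H-chromene-8-carbaldehyde
Product: 13 N'-[(E)-(7-methoxy-2-oxo-2H-chromen-8-yl)methylidene]-4-methylbenzenesulfonohydrazide
Conditions: TsNHNH2 (1.05 equiv), MeOH, rt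
Reagents that add atoms: 4-methylbenzenesulfonohydrazide (Cc1ccc(cc1)S(=O)(=O)NN)
Why: Condensation of the aryl aldehyde with tosylhydrazide gives the crystalline E-tosylhydrazone, the stable precursor of the diazo compound used next.

**Step 7**
Reactants: 13 N'-[(E)-(7-methoxy-2-oxo-2H-chromen-8-yl)methylidene]-4-methylbenzenesulfonohydrazide (1.5 equiv); 10 (1S,2S)-2-(7-methoxy-2-oxo-2H-chromen-6-yl)-1,4-dimethylcyclohex-3-ene-1-carbaldehyde
Product: 17 7-methoxy-6-[(1R,6R)-6-[(E)-2-(7-methoxy-2-oxo-2H-chromen-8-yl)ethenyl]-3,6-dimethylcyclohex-2-en-1-yl]-2H-chromen-2-one, via sodium salt 14 (not isolated), via diazo compound 15 (not isolated), via phosphite ylide 16 (not isolated)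
Conditions: NaH (1.0 equiv), THF, 0 °C, then solvent removed; 10, P(OMe)3 (1.5 equiv), chloro(5,10,15,20-tetraphenylporphyrinato)iron (1 mol%), BnEt3NCl (10 mol%), toluene, 40 °C
Reagents that add atoms: none
Why: Bamford–Stevens diazo generation, iron-carbene transfer to P(OMe)3 and Wittig olefination (tosylhydrazone-salt olefination of aldehydes) turn the formyl carbon of 12 from an acceptor into a donor (diazo, then semi-stabilised ylide) that attacks the hindered, non-enolisable formyl carbon of 10, so two former carbonyl carbons are joined under near-neutral conditions that the lactones tolerate, with the E selectivity typical of phosphite-derived benzylic ylides and without touching either stereocentre.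

## Compound list

1 | 5-bromo-2-hydroxy-4-methoxybenzaldehyde | O=Cc1cc(Br)c(OC)cc1O | starting material
2 | ethyl 2-(triphenyl-λ5-phosphanylidene)acetate | CCOC(=O)C=P(c1ccccc1)(c1ccccc1)c1ccccc1 | starting material
3 | ethyl (E)-3-(5-bromo-2-hydroxy-4-methoxyphenyl)prop-2-enoate (not isolated; isomerises and lactonises in the flask) | CCOC(=O)/C=C/c1cc(Br)c(OC)cc1O | intermediate
4 | 6-bromo-7-methoxy-2H-chromen-2-one | COc1cc2oc(=O)ccc2cc1Br | intermediate
5 | 2-methylbut-3-en-2-ol | CC(C)(O)C=C | starting material
6 | 6-[(E)-3-hydroxy-3-methylbut-1-en-1-yl]-7-methoxy-2H-chromen-2-one | COc1cc2oc(=O)ccc2cc1/C=C/C(C)(C)O | intermediate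
7 | (E)-4-(7-methoxy-2-oxo-2H-chromen-6-yl)-2-methylbut-3-en-2-yl methanesulfonate (not isolated) | COc1cc2oc(=O)ccc2cc1/C=C/C(C)(C)OS(C)(=O)=O | intermediate
8 | 7-methoxy-6-[(E)-3-methylbuta-1,3-dien-1-yl]-2H-chromen-2-one | COc1cc2oc(=O)ccc2cc1/C=C/C(C)=C | intermediate
9 | 2-methylprop-2-enal (methacrolein) | CC(=C)C=O | starting material
10 | (1S,2S)-2-(7-methoxy-2-oxo-2H-chromen-6-yl)-1,4-dimethylcyclohex-3-ene-1-carbaldehyde (aryl and CHO cis) | COc1cc2oc(=O)ccc2cc1[C@@H]1C=C(C)CC[C@]1(C)C=O | intermediate
11 | 7-hydroxy-2-oxo-2H-chromene-8-carbaldehyde | O=Cc1c(O)ccc2ccc(=O)oc12 | starting material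
12 | 7-methoxy-2-oxo-2H-chromene-8-carbaldehyde | O=Cc1c(OC)ccc2ccc(=O)oc12 | intermediate
13 | N'-[(E)-(7-methoxy-2-oxo-2H-chromen-8-yl)methylidene]-4-methylbenzenesulfonohydrazide | Cc1ccc(cc1)S(=O)(=O)N/N=C/c1c(OC)ccc2ccc(=O)oc12 | intermediate
14 | sodium salt of tosylhydrazone 13 (not isolated) | [Na+].Cc1ccc(cc1)S(=O)(=O)[N-]/N=C/c1c(OC)ccc2ccc(=O)oc12 | intermediate
15 | 8-(diazomethyl)-7-methoxy-2H-chromen-2-one (not isolated) | [N-]=[N+]=Cc1c(OC)ccc2ccc(=O)oc12 | intermediate
16 | trimethoxy[(7-methoxy-2-oxo-2H-chromen-8-yl)methylidene]-λ5-phosphane (not isolated) | COP(OC)(OC)=Cc1c(OC)ccc2ccc(=O)oc12 | intermediate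
17 | 7-methoxy-6-[(1R,6R)-6-[(E)-2-(7-methoxy-2-oxo-2H-chromen-8-yl)ethenyl]-3,6-dimethylcyclohex-2-en-1-yl]-2H-chromen-2-one (CNP0287121.3; aryl and styryl cis) | COc1cc2oc(=O)ccc2cc1[C@@H]1C=C(C)CC[C@]1(C)/C=C/c1c(OC)ccc2ccc(=O)oc12 | target

## Step count and risks

Total steps: 7. Longest linear sequence: 5 steps (steps 1, 2, 3, 4, 7); steps 5 and 6 form the second branch.

**Most likely to fail: step 7.** The carbene and ylide sit on an ortho,ortho'-disubstituted arene and must reach a neopentyl-type aldehyde. Azine formation from the diazo compound and incomplete E selectivity are the expected losses. The fallback sets out from 12 and 10 and comes back at 17. It keeps the same donor carbon but separates C–C bond formation from alkene formation. Aldehyde 12 is condensed with hydrazine hydrate (THF, rt) to the N-unsubstituted hydrazone (E)-8-(hydrazinylidenemethyl)-7-methoxy-2H-chromen-2-one F1. Under [RuCl2(p-cymene)]2, Me2PCH2CH2PMe2 and catalytic K3PO4 (THF, 45 °C), the hydrazone carbon adds to aldehyde 10 with loss of N2. This gives the secondary alcohol 7-methoxy-6-[(1R,6S)-6-[1-hydroxy-2-(7-methoxy-2-oxo-2H-chromen-8-yl)ethyl]-3,6-dimethylcyclohex-2-en-1-yl]-2H-chromen-2-one F2 as both carbinol epimers. Syn-dehydration with methyl N-(triethylammoniosulfonyl)carbamate (Burgess reagent; benzene, 50 °C) removes a benzylic hydrogen and gives the E-alkene 17.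

**Second: step 4.** The lactone carbonyl can bind the cationic boron catalyst, the electron-rich diene can oligomerise under acid, and the endo/exo ratio with an α-methyl dienophile is not guaranteed. The fallback sets out from 8 and comes back at 10. An iminium-catalysed Diels–Alder reaction of 8 with acrolein is run with (5R)-5-benzyl-2,2,3-trimethylimidazolidin-4-one hydrochloride or its antipode, whichever delivers the adduct drawn (CH3NO2/H2O, 0 °C). It gives the endo aldehyde (1S,2R)-2-(7-methoxy-2-oxo-2H-chromen-6-yl)-4-methylcyclohex-3-ene-1-carbaldehyde F3. Enolisation with KOtBu and methylation with MeI (THF, −78 °C to 0 °C) then brings the methyl group in anti to the neighbouring aryl group and gives 10. The formyl-bearing centre is re-set in this alkylation, and the aryl-bearing centre carries the enantiopurity.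

**Third: step 3.** The tertiary mesylate can be trapped by chloride, and diene 8 dimerises by [4+2] cycloaddition on standing or warming. The fallback sets out from 4 and comes back at 8. Hydroboration of 2-methylbut-1-en-3-yne with pinacolborane ((C5H5)2Zr(H)Cl cat., Et3N, 60 °C) gives (E)-4,4,5,5-tetramethyl-2-(3-methylbuta-1,3-dien-1-yl)-1,3,2-dioxaborolane F4. Suzuki–Miyaura coupling of the boronate with bromide 4 (Pd(PPh3)4, K3PO4, dioxane/H2O, 70 °C, acidic work-up) installs the intact diene and gives 8 without passing through alcohol 6 or any elimination.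

## Further compounds

F1 | step 7 | (E)-8-(hydrazinylidenemethyl)-7-methoxy-2H-chromen-2-one | N/N=C/c1c(OC)ccc2ccc(=O)oc12
F2 | step 7 | 7-methoxy-6-[(1R,6S)-6-[1-hydroxy-2-(7-methoxy-2-oxo-2H-chromen-8-yl)ethyl]-3,6-dimethylcyclohex-2-en-1-yl]-2H-chromen-2-one (carbinol epimers) | COc1cc2oc(=O)ccc2cc1[C@@H]1C=C(C)CC[C@]1(C)C(O)Cc1c(OC)ccc2ccc(=O)oc12
F3 | step 4 | (1S,2R)-2-(7-methoxy-2-oxo-2H-chromen-6-yl)-4-methylcyclohex-3-ene-1-carbaldehyde | COc1cc2oc(=O)ccc2cc1[C@@H]1C=C(C)CC[C@@H]1C=O
F4 | step 3 | (E)-4,4,5,5-tetramethyl-2-(3-methylbuta-1,3-dien-1-yl)-1,3,2-dioxaborolane | CC(=C)/C=C/B1OC(C)(C)C(C)(C)O1
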